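The runs were computed from invented constants; the scatter is artificial.

Read this flask as a ladder of rates, and carry the bottom rung down with you. Each rung is a first-order constant: the logarithm of the ratio of [starting material] at the two ends of an interval, divided by the length of that interval.

| flask | starting material | free catalyst | time |
|---|---|---|---|
| Monday's | 150 mM | 15.0 mM |  |
| Thursday's | 450 mM | 15.0 mM |  |
| Saturday's | 150 mM | 45.0 mM |  |
| Sunday's | 150 mM | 110 mM | 23 min |

| run | time / min | [starting material] / mM |
|---|---|---|
| Monday's run | 0.92 | 138.8 |
| Monday's run | 1.8 | 127.7 |
| Monday's run | 3.3 | 107.7 |
| Monday's run | 6.3 | 81.9 |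
| Monday's run | 12 | 50.8 |
| Monday's run | 23 | 30.4 |
| Thursday's run | 0.92 | 427.1 |
| Thursday's run | 1.8 | 407.3 |
| Thursday's run | 3.3 | 373.6 |
| Thursday's run | 6.3 | 307.8 |
| Thursday's run | 12 | 206.5 |
| Thursday's run | 23 | 100.3 |
| Saturday's run | 0.92 | 123.7 |
| Saturday's run | 1.8 | 103.9 |
| Saturday's run | 3.3 | 78.1 |
| Saturday's run | 6.3 | 48.2 |
| Saturday's run | 12 | 27.2 |
| Saturday's run | 23 | 18.1 |

(each reading ± 0.8 mM)

- order of the initial rate in [starting material], near the charge of the Monday's run, the rate being that where two percent of its starting material are target (one fixed amount of target, the same in the runs compared)
- order of the initial rate in [free catalyst], near the charge of the Monday's run, the rate being that where two percent of its starting material are target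
- starting material in the Sunday's run at 23 min, as a share of the starting material charged

- Overall: starting material -> target, with free catalyst as catalyst.
- Constant volume, constant temperature.
- The analysis sees a species whether free or bound.
- An order is taken over about fifteen percent of the charge, up and down.

Saturday's opening gives 0.210 min⁻¹, faster than Monday's 0.0843 min⁻¹, and Monday's is faster than Thursday's 0.0568 min⁻¹. Saturday's last interval, from 12 min to 23 min, gives 0.0370 min⁻¹, lower than each opening. Call this pseudo-first-order constant the tail constant. Integrated, it says that [starting material] at a later time is the earlier value times the exponential of minus the tail constant times the elapsed time.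

To use it on Sunday's run, you need that run's clock. Saturday's run stood at 48.2 mM at 6.3 min, near Monday's 50.8 mM at 12 min, so by these readings its clock ran about 1.90 times as fast on 3.00 times the catalyst, which is a power of 0.587. As an estimate, that power makes Sunday's clock 1.69 times as fast as Saturday's, so Sunday's run should reach 18.1 mM at 13.6 min. If the tail constant holds on Sunday, the remaining 9.38 min bring it to 12.8 mM, or 8.52% of the charge.

The forecast gives 0.66 (0.52 to 0.8) for the order in [starting material], 0.74 (0.6 to 0.9) for the order in [free catalyst], and 12% (10% to 15%) for Sunday's run. Of Saturday's stall it says: “It looks like reversibility”. Your reckoning for Sunday's run differs, lying lower than the forecast's share.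

The flask gives an order of 0.67 in [starting material] and 0.91 in [free catalyst], and Sunday's run stands at 7.55% of its charge at 23 min, lower than both the forecast's 12% and your 8.52%.

    free catalyst + starting material ⇌ catalyst-substrate complex, settled at all times (2.330 M⁻¹)
    catalyst-substrate complex + starting material ⇌ doubly bound catalyst, settled at all times (66.10 M⁻¹)
    doubly bound catalyst → target + catalyst-substrate complex (1.206 min⁻¹)
    free catalyst + target → spent catalyst + target (1.458 M⁻¹ min⁻¹)
    starting material → decomposed substrate (0.01770 min⁻¹)

The step from free catalyst and target to spent catalyst and target moves the readings by 11 in units of the scatter, as a root mean square. On Monday's run, Saturday's tail constant carries 50.8 mM at 12 min to 33.8 mM at 23 min, and the reading there is 30.4 mM.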